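Retrosynthesis: the C12–C13 bond is cut first (alkylzinc + 2-iodoalkene), then the lactone C8–O bond together with C6–C7 of ring B, then C9–C11 (sigmatropic), C5–C6, and the C9–C10 bond of a bridged lactone.
Forward: ring A comes from 2,6-dimethylcyclohexanone; a C18–O–C9 lactone bridge ties C4 to C10; C6 is added on that template; opening the bridge and a Claisen step give the seco aldehyde acid; ring B and the 8,12-lactone ring close together; the C13–C19 arm (from L-tartrate) is joined last and C18 is oxidised at the end.
Enabling feature: the 6-hydroxyl and the C8 oxygen sit 1,3 to each other across the C7 methylene of ring B, and C12 is three atoms from C8, so a C6 aldehyde, a C7=C8 isopropenyl group and a C12 acid on C9 can form ring B (C5–C10) and the five-membered lactone ring in one operation.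
Stereochemistry: C4 by ligand-controlled Pd allylation; C10 by the lactone tether; C5 by hydroboration on the bridged template; C9 by the chair Claisen transition state; C6 and C8 by the chair Prins transition state; C14/C15 from L-tartrate; C16 by reagent-controlled alkynylation.

Key step: step 17

Remark on the chemistry: positions are numbered as in the labdane skeleton (C1–C12 and C17–C20 for the bicyclic core, C13–C19 for the butenolide arm), α is the face of H-5, and the 6-hydroxy 18-aldehyde is taken in the open, non-hemiacetal form that the given structure shows.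

Step 1
Reactants: 1 2,6-dimethylcyclohexanone; 2 allyl chloroformate
Product: 3 allyl 2,6-dimethylcyclohex-1-en-1-yl carbonate
Conditions: LiHMDS, TMEDA, THF, 0 °C; then 2, −78 °C
Reagents that add atoms: none
Why: O-acylation of the only possible (tetrasubstituted) lithium enolate by the chloroformate gives the allyl enol carbonate needed for the decarboxylative Tsuji allylation, and no stereocentre of consequence is formed.

Step 2
Reactants: 3 allyl enol carbonate
Product: 4 (2S)-2-allyl-2,6-dimethylcyclohexanone
Conditions: Pd2(dba)3 (2.5 mol %), (S)-t-BuPHOX (6 mol %), THF, 25 °C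
Reagents that add atoms: none
Why: Decarboxylative asymmetric Tsuji allylation, in which loss of CO2 gives a PHOX-ligated π-allylpalladium enolate that is alkylated at the tetrasubstituted carbon, so the ligand sets the quaternary centre (future C4, expected 2S by analogy with 2-methylcyclohexanone enol carbonates) while the C6 methine stays a mixture that is erased in step 6.

Step 3
Reactants: 4 allyl ketone
Product: 5 (2S)-2,6-dimethyl-2-[(E)-prop-1-en-1-yl]cyclohexanone
Conditions: RuHCl(CO)(PPh3)3 (3 mol %), toluene, 100 °C
Reagents that add atoms: none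
Why: Ruthenium hydride-catalysed alkene isomerisation moves the terminal double bond one position to the more substituted (E)-propenyl group and stops there because the neighbouring carbon is quaternary.

Step 4
Reactants: 5 propenyl ketone
Product: 7 (2S)-2-(hydroxymethyl)-2,6-dimethylcyclohexanone, via keto aldehyde 6 (not isolated)
Conditions: O3, CH2Cl2/MeOH, −78 °C; Me2S; then NaBH4, MeOH, −78 °C
Reagents that add atoms: ozone, [O-][O+]=O
Why: Ozonolysis cuts the propenyl group down to the one-carbon aldehyde on the quaternary centre, and borohydride at −78 °C reduces this aldehyde much faster than the ketone flanked by the quaternary carbon, so C18 is obtained as CH2OH with the stereocentre untouched.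

Step 5
Reactants: 7 hydroxymethyl ketone
Product: 8 [(1S)-1,3-dimethyl-2-oxocyclohexyl]methyl 1H-imidazole-1-carboxylate
Conditions: 1,1'-carbonyldiimidazole, CH2Cl2, rt
Reagents that add atoms: 1,1'-carbonyldiimidazole, O=C(n1ccnc1)n1ccnc1
Why: Acyl transfer from carbonyldiimidazole to the primary alcohol gives an isolable imidazole carboxylate, an acylating tether held on the face of C18.

Step 6
Reactants: 8 imidazole carboxylate
Product: 9 (1S,5S)-1,5-dimethyl-3-oxabicyclo[3.3.1]nonane-2,9-dione
Conditions: KHMDS, THF (high dilution), −78 °C to 0 °C; aq. NH4Cl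
Reagents that add atoms: none
Why: Intramolecular Claisen (Dieckmann-type) acylation in which the only enolate that can form (C5/C10) attacks the tethered carbamate through a six-membered transition state, so the new C9 carbonyl can only arrive cis to C18, which fixes C10 (methyl β) relative to C4, and since imidazolide can reopen any O-acylated enol carbonate the C-acylated bridged keto lactone is expected to accumulate.

Step 7
Reactants: 9 bridged keto lactone
Product: 10 (1S,5R)-1,5-dimethyl-9-methylidene-3-oxabicyclo[3.3.1]nonan-2-one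
Conditions: Zn, CH2Br2, TiCl4, THF/CH2Cl2, 0 °C to rt
Reagents that add atoms: dibromomethane, BrCBr
Why: Lombardo–Takai methylenation with the non-basic gem-dimetallic reagent converts hindered ketones into methylene groups and leaves lactones alone, which installs C6 on C5 and at the same time removes the base-sensitive 1,3-dicarbonyl unit.

Step 8
Reactants: 10 methylene lactone
Product: 11 9-(hydroxymethyl)-1,5-dimethyl-3-oxabicyclo[3.3.1]nonan-2-one with the CH2OH group on the carbocycle side
Conditions: BH3·SMe2, THF, 0 °C to rt; then 30 % H2O2, aq. NaOAc, 0 °C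
Reagents that add atoms: hydrogen peroxide, OO
Why: Hydroboration–oxidation places boron on the terminal carbon, and on the rigid bicyclo[3.3.1] template hydrogen should be delivered to C5 from the side of the lactone ring (one syn-axial hydrogen and a flat ester) instead of the carbocycle side (two syn-axial hydrogens), which gives H-5 α and C6 β.

Step 9
Reactants: 11 hydroxymethyl lactone
Product: 12 tert-butyldimethylsilyl ether of 11
Conditions: TBSCl, imidazole, DMF, rt
Reagents that add atoms: tert-butyldimethylsilyl chloride, C[Si](C)(Cl)C(C)(C)C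
Why: Standard silylation of the primary alcohol protects the C6 oxygen for the hydride and base steps that follow.

Step 10
Reactants: 12 silyl ether lactone
Product: 13 bridged lactol (2-hydroxy analogue of 12; both anomers)
Conditions: DIBAL-H (1.2 equiv), CH2Cl2, −78 °C; Rochelle salt
Reagents that add atoms: none
Why: DIBAL-H at −78 °C stops at the tetrahedral aluminium hemiacetal, so work-up gives the lactol, the masked form of the C9 aldehyde.

Step 11
Reactants: 13 lactol
Product: 14 ethyl (E)-2-methyl-3-(ring A)prop-2-enoate with free C18 hydroxyl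
Conditions: Ph3P=C(Me)CO2Et, toluene, 110 °C
Reagents that add atoms: ethyl 2-(triphenylphosphoranylidene)propanoate, CCOC(=O)C(C)=P(c1ccccc1)(c1ccccc1)c1ccccc1
Why: Wittig olefination of the ring-opened hydroxy aldehyde tautomer with the stabilised α-branched ylide gives the (E)-trisubstituted enoate (C9=C8 with the C8 methyl cis to C10) and releases the C18 hydroxyl.

Step 12
Reactants: 14 hydroxy enoate
Product: 15 18-O-(2-naphthylmethyl) ether of 14
Conditions: NaH, 2-(bromomethyl)naphthalene, Bu4NI (cat.), THF/DMF, 0 °C to rt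
Reagents that add atoms: 2-(bromomethyl)naphthalene, BrCc1ccc2ccccc2c1
Why: Williamson etherification puts the 2-naphthylmethyl group on O18, a benzyl-type ether that survives Lewis acids, hydrides and fluoride and can later be removed oxidatively in the presence of alkenes.

Step 13
Reactants: 15 enoate
Product: 16 (E)-allylic alcohol (C7 hydroxyl)
Conditions: DIBAL-H (2.5 equiv), CH2Cl2, −78 °C
Reagents that add atoms: none
Why: DIBAL-H 1,2-reduction of the unsaturated ester gives the primary allylic alcohol required for the Claisen step without touching the silyl or naphthylmethyl ethers.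

Step 14
Reactants: 16 allylic alcohol
Product: 18 ethyl ester carrying the C9 stereocentre and the isopropenyl group, via ketene acetal 17 (not isolated)
Conditions: MeC(OEt)3, EtCO2H (cat.), 140 °C, ethanol distilled off
Reagents that add atoms: triethyl orthoacetate, CCOC(C)(OCC)OCC
Why: Johnson–Claisen rearrangement in which the mixed ketene acetal reacts through a chair transition state with the C10 methyl in the alkene plane next to the cis C8 methyl (least A(1,3) strain) and the new C9–C11 bond forming on the face away from C5 and its silyloxymethyl arm, which should give the C9 configuration of the target together with the isopropenyl group (C7=C8) and the C11–C12 ester.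

Step 15
Reactants: 18 silyl ether ester
Product: 20 hydroxy acid (C6 hydroxyl; C12 acid), via hydroxy ester 19 (not isolated)
Conditions: TBAF, THF, rt; then LiOH, MeOH/H2O, rt; cold dilute HCl to pH 3
Reagents that add atoms: lithium hydroxide, [Li+].[OH-]
Why: Fluoride removes the primary silyl ether and hydroxide then saponifies the ester, both under non-acidic conditions, because acid would add the carboxyl group across the isopropenyl group.

Step 16
Reactants: 20 hydroxy acid
Product: 21 seco aldehyde acid (C6 aldehyde; C7=C8 isopropenyl on C9; C12 acid)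
Conditions: Dess–Martin periodinane, NaHCO3, CH2Cl2, 0 °C
Reagents that add atoms: none
Why: Dess–Martin oxidation of the primary alcohol under bicarbonate buffer gives the aldehyde without over-oxidation and without epimerising the hindered C5 centre.

Step 17
Reactants: 21 seco aldehyde acid
Product: 22 6α-hydroxy-18-(2-naphthylmethoxy)-13,14,15,16-tetranorlabdan-12,8α-olide
Conditions: Me2AlCl (2.5 equiv), CH2Cl2, −78 °C; quench at −78 °C with aq. Rochelle salt
Reagents that add atoms: none
Why: Proposed new method: the first equivalent of Me2AlCl turns the acid into an aluminium carboxylate (methane is lost) and a second activates the C6 aldehyde, the terminal carbon C7 of the isopropenyl group attacks C6 to form the C6–C7 bond and ring B, and the carboxylate oxygen on the C9 arm captures the tertiary C8 cation before proton loss to close the lactone. The closest known reactions are the alkylaluminium halide-promoted type 2 carbonyl-ene and Prins cyclisations of unsaturated aldehydes and the carboxylic acid-terminated cationic cyclisations that give 8,12-olides of this decalin type. Ring B closes in a 6-endo mode with respect to the C7=C8 alkene through a chair transition state fused trans to ring A, and the lactone ring closes by five-membered O–C8 bond formation onto the cation. C6 is set by the aldehyde oxygen taking the equatorial (α) position of that chair, away from the axial C4 and C10 methyls, and C8 by attack of the carboxylate on the α face, because the β face is covered by the axial C10 methyl, which gives the trans-fused lactone with the C8 methyl axial. The step needs cation capture to outrun proton loss and the trans lactone to survive, and the substrate secures this by holding the nucleophile three atoms from C8 on the equatorial C9 arm, while the proton-scavenging aluminium reagent at −78 °C prevents acid equilibration to the cis lactone.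

Step 18
Reactants: 22 hydroxy lactone
Product: 23 18-(2-naphthylmethoxy)-13,14,15,16-tetranorlabdane-6α,8α,12-triol
Conditions: LiAlH4, THF, 0 °C to rt
Reagents that add atoms: none
Why: LiAlH4 reduces the lactone to the primary C12 alcohol and frees the tertiary C8 hydroxyl, while the naphthylmethyl ether is inert.

Step 19
Reactants: 23 triol
Product: 24 6,8,12-tris(triethylsilyl) ether of 23
Conditions: TESOTf (3.6 equiv), 2,6-lutidine, CH2Cl2, −78 °C to 0 °C
Reagents that add atoms: triethylsilyl trifluoromethanesulfonate, CC[Si](CC)(CC)OS(=O)(=O)C(F)(F)F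
Why: The silyl triflate silylates primary, hindered secondary and tertiary hydroxyls alike, so all three are capped in one operation and the C8 oxygen can no longer displace a leaving group at C12.

Step 20
Reactants: 24 tris(silyl) ether
Product: 25 6α,8α-bis(triethylsilyloxy)-18-(2-naphthylmethoxy)-13,14,15,16-tetranorlabdan-12-ol
Conditions: PPTS (cat.), MeOH/CH2Cl2, 0 °C
Reagents that add atoms: none
Why: Mild acid-catalysed methanolysis cleaves the unhindered primary triethylsilyl ether far faster than the hindered secondary and tertiary ones.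

Step 21
Reactants: 25 primary alcohol
Product: 26 12-iodo-6α,8α-bis(triethylsilyloxy)-18-(2-naphthylmethoxy)-13,14,15,16-tetranorlabdane
Conditions: I2, PPh3, imidazole, CH2Cl2, 0 °C
Reagents that add atoms: iodine, II
Why: Appel-type iodination converts the primary alcohol into the iodide by SN2 displacement of the oxyphosphonium intermediate, with both remaining hydroxyls masked.

Step 22
Reactants: 27 dimethyl L-tartrate
Product: 28 dimethyl (2R,3R)-2,3-bis(tert-butyldimethylsilyloxy)butanedioate
Conditions: TBSOTf, 2,6-lutidine, CH2Cl2, 0 °C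
Reagents that add atoms: tert-butyldimethylsilyl trifluoromethanesulfonate, C[Si](C)(OS(=O)(=O)C(F)(F)F)C(C)(C)C
Why: Silylation of both secondary hydroxyls of the tartrate, whose (2R,3R) centres become C14 and C15 of the target (14,15-syn).

Step 23
Reactants: 28 bis(silyl) tartrate
Product: 30 methyl (2R,3S)-2,3-bis(tert-butyldimethylsilyloxy)pent-4-ynoate, via aldehyde ester 29 (not isolated)
Conditions: DIBAL-H (1.0 equiv), CH2Cl2, −78 °C; then MeOH, K2CO3, dimethyl (1-diazo-2-oxopropyl)phosphonate, 0 °C to rt
Reagents that add atoms: dimethyl (1-diazo-2-oxopropyl)phosphonate, CC(=O)C(=[N+]=[N-])P(=O)(OC)OC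
Why: Half-reduction of one of the two equivalent ester groups to the aldehyde (statistical, over-reduced material is separated) followed in the same flask by Ohira–Bestmann homologation at 0 °C, to limit epimerisation next to the aldehyde, gives the terminal alkyne whose inner carbon is C13.

Step 24
Reactants: 30 alkyne ester
Product: 32 methyl (2R,3R)-2,3-bis(tert-butyldimethylsilyloxy)-4-iodopent-4-enoate, via alkenylborane 31 (not isolated)
Conditions: B-iodo-9-BBN, pentane/CH2Cl2, −20 °C; then AcOH, 0 °C
Reagents that add atoms: B-iodo-9-borabicyclo[3.3.1]nonane, IB1C2CCCC1CCC2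
Why: Syn haloboration puts boron on the terminal carbon and iodine on the internal one, and protonolysis of the C–B bond by acetic acid leaves the 2-iodo-1-alkene (net Markovnikov hydroiodination) under conditions that silyl ethers and esters tolerate.

Step 25
Reactants: 32 iodoalkene ester
Product: 33 (2R,3R)-2,3-bis(tert-butyldimethylsilyloxy)-4-iodopent-4-enal
Conditions: DIBAL-H (1.1 equiv), toluene, −78 °C
Reagents that add atoms: none
Why: DIBAL-H at −78 °C reduces the α-silyloxy ester to the aldehyde through a stable aluminium hemiacetal.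

Step 26
Reactants: 33 aldehyde
Product: 34 methyl 4-hydroxy-5,6-bis(tert-butyldimethylsilyloxy)-7-iodooct-7-en-2-ynoate with the (4R) carbinol (C16)
Conditions: methyl propiolate, Me2Zn, ProPhenol ligand (20 mol %, the enantiomer that gives the R carbinol), Ph3PO (40 mol %), toluene, 0 °C
Reagents that add atoms: methyl propiolate, C#CC(=O)OC
Why: Zinc–ProPhenol-catalysed addition of the zinc acetylide of methyl propiolate to the aldehyde is reagent-controlled, and the ligand enantiomer is chosen to give the (R)-carbinol (15,16-syn), which has to override the Felkin–Anh preference of the α-silyloxy aldehyde.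

Step 27
Reactants: 34 hydroxy ynoate
Product: 36 5-substituted 4-methylfuran-2(5H)-one carrying the bis(silyloxy) iodoalkene arm (C13–C19 fragment), via hydroxy enoate 35 (not isolated)
Conditions: Me2CuLi (from MeLi and CuI), THF, −78 °C; then aq. NH4Cl/AcOH, rt
Reagents that add atoms: methyllithium (used as lithium dimethylcuprate), [Li]C
Why: Syn carbocupration of the ynoate puts the methyl on C17 and leaves the ester cis to the carbinol carbon, so the (Z)-hydroxy enoate lactonises on mild acidic work-up to the 4-methylbutenolide, the cuprate being kept at −78 °C to spare the vinyl iodide.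

Step 28
Reactants: 26 primary iodide; 36 iodoalkene butenolide
Product: 38 fully protected coupled product (C12–C13 bond formed), via alkylzinc iodide 37 (not isolated)
Conditions: Zn dust, LiCl, THF, 40 °C; then 36, PdCl2(dppf) (5 mol %), THF/DMA, 40 °C
Reagents that add atoms: none
Why: Negishi coupling, in which zinc insertion into the primary C–I bond gives a functional-group-tolerant alkylzinc iodide that couples with the 2-iodoalkene under palladium catalysis (dppf suppresses β-hydride elimination) and forms C12–C13 without base, so without risk to the butenolide.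

Step 29
Reactants: 38 naphthylmethyl ether
Product: 39 C18 primary alcohol
Conditions: DDQ, CH2Cl2/pH 7 buffer, 0 °C
Reagents that add atoms: none
Why: DDQ oxidises the electron-rich naphthylmethyl ether to an oxocarbenium ion that is hydrolysed, which frees only the C18 hydroxyl and leaves silyl ethers, alkenes and the butenolide untouched.

Step 30
Reactants: 39 C18 alcohol
Product: 40 C18 aldehyde (tetrasilyl ether of the target)
Conditions: Dess–Martin periodinane, NaHCO3, CH2Cl2, 0 °C
Reagents that add atoms: none
Why: Dess–Martin oxidation of the only free hydroxyl gives the C18 aldehyde, which has no α-hydrogen and cannot epimerise.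

Step 31
Reactants: 40 tetrasilyl ether
Product: 41 CNP0156243.1
Conditions: HF·pyridine, pyridine/THF, 0 °C to rt
Reagents that add atoms: none
Why: Buffered hydrogen fluoride removes the two triethylsilyl and two tert-butyldimethylsilyl ethers under mildly acidic, non-basic conditions that leave the butenolide, the aldehyde and the tertiary and allylic alcohols intact.

Compound list
1 | 2,6-dimethylcyclohexanone (cis/trans mixture) | CC1CCCC(C)C1=O | starting material
2 | allyl chloroformate | C=CCOC(Cl)=O | starting material
3 | allyl 2,6-dimethylcyclohex-1-en-1-yl carbonate (racemic) | C=CCOC(=O)OC1=C(C)CCCC1C | intermediate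
4 | (2S)-2-allyl-2,6-dimethylcyclohexanone (C6 epimers; C2 is the later C4, allyl on the α face) | CC1CCC[C@@](C)(CC=C)C1=O | intermediate
5 | (2S)-2,6-dimethyl-2-[(E)-prop-1-en-1-yl]cyclohexanone (C6 epimers) | CC1CCC[C@@](C)(/C=C/C)C1=O | intermediate
6 | (1S)-1,3-dimethyl-2-oxocyclohexane-1-carbaldehyde (not isolated) | CC1CCC[C@@](C)(C=O)C1=O | intermediate
7 | (2S)-2-(hydroxymethyl)-2,6-dimethylcyclohexanone (C6 epimers) | CC1CCC[C@@](C)(CO)C1=O | intermediate
8 | [(1S)-1,3-dimethyl-2-oxocyclohexyl]methyl 1H-imidazole-1-carboxylate | CC1CCC[C@@](C)(COC(=O)n2ccnc2)C1=O | intermediate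
9 | (1S,5S)-1,5-dimethyl-3-oxabicyclo[3.3.1]nonane-2,9-dione (C5 ketone; C4–C18H2–O–C9(=O)–C10 bridge on the α face; both methyls β) | O=C1[C@@]2(C)CCC[C@@](C)(CO1)C2=O | intermediate
10 | (1S,5R)-1,5-dimethyl-9-methylidene-3-oxabicyclo[3.3.1]nonan-2-one | O=C1[C@@]2(C)CCC[C@@](C)(CO1)C2=C | intermediate
11 | 9-(hydroxymethyl)-1,5-dimethyl-3-oxabicyclo[3.3.1]nonan-2-one, CH2OH (C6) on the carbocycle side, H-5 toward the ring oxygen | O=C1[C@@]2(C)CCC[C@@](C)(CO1)[C@@H]2CO | intermediate
12 | tert-butyldimethylsilyl ether of 11 | O=C1[C@@]2(C)CCC[C@@](C)(CO1)[C@@H]2CO[Si](C)(C)C(C)(C)C | intermediate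
13 | bridged lactol from 12 (C9 hemiacetal, both anomers) | OC1[C@@]2(C)CCC[C@@](C)(CO1)[C@@H]2CO[Si](C)(C)C(C)(C)C | intermediate
14 | ethyl (E)-2-methyl-3-(ring A)prop-2-enoate; ring A: C10 methyl β and enoate α, C5 H α and CH2OTBS β, C4 methyl β and CH2OH α | CCOC(=O)/C(C)=C/[C@@]1(C)CCC[C@@](C)(CO)[C@@H]1CO[Si](C)(C)C(C)(C)C | intermediate
15 | 18-O-(2-naphthylmethyl) ether of 14 | CCOC(=O)/C(C)=C/[C@@]1(C)CCC[C@@](C)(COCc2ccc3ccccc3c2)[C@@H]1CO[Si](C)(C)C(C)(C)C | intermediate
16 | (E)-allylic alcohol from 15 (C7 hydroxyl) | OC/C(C)=C/[C@@]1(C)CCC[C@@](C)(COCc2ccc3ccccc3c2)[C@@H]1CO[Si](C)(C)C(C)(C)C | intermediate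
17 | 1-ethoxyvinyl ether of 16 (ketene acetal, not isolated) | C=C(OCC)OC/C(C)=C/[C@@]1(C)CCC[C@@](C)(COCc2ccc3ccccc3c2)[C@@H]1CO[Si](C)(C)C(C)(C)C | intermediate
18 | ethyl 3-(ring A)-4-methylpent-4-enoate (C9 as in the target; isopropenyl on C9; C6 as CH2OTBS; C18 as CH2O-naphthylmethyl) | CCOC(=O)C[C@@H](C(C)=C)[C@@]1(C)CCC[C@@](C)(COCc2ccc3ccccc3c2)[C@@H]1CO[Si](C)(C)C(C)(C)C | intermediate
19 | hydroxy ester (18 without the silyl group; not isolated) | CCOC(=O)C[C@@H](C(C)=C)[C@@]1(C)CCC[C@@](C)(COCc2ccc3ccccc3c2)[C@@H]1CO | intermediate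
20 | hydroxy acid (C6 hydroxyl, C12 acid) | OC(=O)C[C@@H](C(C)=C)[C@@]1(C)CCC[C@@](C)(COCc2ccc3ccccc3c2)[C@@H]1CO | intermediate
21 | seco aldehyde acid: ring A with C5 formyl (C6), C9 bearing isopropenyl (C7=C8) and CH2CO2H (C11, C12), C18 as CH2O-naphthylmethyl | OC(=O)C[C@@H](C(C)=C)[C@@]1(C)CCC[C@@](C)(COCc2ccc3ccccc3c2)[C@@H]1C=O | intermediate
22 | 6α-hydroxy-18-(2-naphthylmethoxy)-13,14,15,16-tetranorlabdan-12,8α-olide (trans-fused lactone, 8-methyl β) | O=C1C[C@@H]2[C@@]3(C)CCC[C@@](C)(COCc4ccc5ccccc5c4)[C@@H]3[C@@H](O)C[C@@]2(C)O1 | intermediate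
23 | 18-(2-naphthylmethoxy)-13,14,15,16-tetranorlabdane-6α,8α,12-triol | OCC[C@@H]1[C@@]2(C)CCC[C@@](C)(COCc3ccc4ccccc4c3)[C@@H]2[C@@H](O)C[C@@]1(C)O | intermediate
24 | 6,8,12-tris(triethylsilyl) ether of 23 | CC[Si](CC)(CC)OCC[C@@H]1[C@@]2(C)CCC[C@@](C)(COCc3ccc4ccccc4c3)[C@@H]2[C@@H](O[Si](CC)(CC)CC)C[C@@]1(C)O[Si](CC)(CC)CC | intermediate
25 | 6α,8α-bis(triethylsilyloxy)-18-(2-naphthylmethoxy)-13,14,15,16-tetranorlabdan-12-ol | OCC[C@@H]1[C@@]2(C)CCC[C@@](C)(COCc3ccc4ccccc4c3)[C@@H]2[C@@H](O[Si](CC)(CC)CC)C[C@@]1(C)O[Si](CC)(CC)CC | intermediate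
26 | 12-iodo-6α,8α-bis(triethylsilyloxy)-18-(2-naphthylmethoxy)-13,14,15,16-tetranorlabdane | ICC[C@@H]1[C@@]2(C)CCC[C@@](C)(COCc3ccc4ccccc4c3)[C@@H]2[C@@H](O[Si](CC)(CC)CC)C[C@@]1(C)O[Si](CC)(CC)CC | intermediate
27 | dimethyl L-tartrate, dimethyl (2R,3R)-2,3-dihydroxybutanedioate | COC(=O)[C@H](O)[C@@H](O)C(=O)OC | starting material
28 | dimethyl (2R,3R)-2,3-bis(tert-butyldimethylsilyloxy)butanedioate | COC(=O)[C@H](O[Si](C)(C)C(C)(C)C)[C@@H](O[Si](C)(C)C(C)(C)C)C(=O)OC | intermediate
29 | methyl (2R,3R)-2,3-bis(tert-butyldimethylsilyloxy)-4-oxobutanoate (not isolated) | O=C[C@H](O[Si](C)(C)C(C)(C)C)[C@@H](O[Si](C)(C)C(C)(C)C)C(=O)OC | intermediate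
30 | methyl (2R,3S)-2,3-bis(tert-butyldimethylsilyloxy)pent-4-ynoate | C#C[C@H](O[Si](C)(C)C(C)(C)C)[C@@H](O[Si](C)(C)C(C)(C)C)C(=O)OC | intermediate
31 | (Z)-2-iodoalkenyl-9-BBN adduct of 30 (boron on the terminal carbon, cis to iodine; not isolated) | I/C(=C\B1C2CCCC1CCC2)[C@H](O[Si](C)(C)C(C)(C)C)[C@@H](O[Si](C)(C)C(C)(C)C)C(=O)OC | intermediate
32 | methyl (2R,3R)-2,3-bis(tert-butyldimethylsilyloxy)-4-iodopent-4-enoate | C=C(I)[C@H](O[Si](C)(C)C(C)(C)C)[C@@H](O[Si](C)(C)C(C)(C)C)C(=O)OC | intermediate
33 | (2R,3R)-2,3-bis(tert-butyldimethylsilyloxy)-4-iodopent-4-enal | C=C(I)[C@H](O[Si](C)(C)C(C)(C)C)[C@@H](O[Si](C)(C)C(C)(C)C)C=O | intermediate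
34 | methyl 4-hydroxy-5,6-bis(tert-butyldimethylsilyloxy)-7-iodooct-7-en-2-ynoate, (4R) carbinol = C16, C5/C6 = C15/C14 from the tartrate | C=C(I)[C@H](O[Si](C)(C)C(C)(C)C)[C@@H](O[Si](C)(C)C(C)(C)C)[C@H](O)C#CC(=O)OC | intermediate
35 | methyl (Z)-4-hydroxy-3-methyl-5,6-bis(tert-butyldimethylsilyloxy)-7-iodoocta-2,7-dienoate (not isolated) | C=C(I)[C@H](O[Si](C)(C)C(C)(C)C)[C@@H](O[Si](C)(C)C(C)(C)C)[C@H](O)/C(C)=C\C(=O)OC | intermediate
36 | (5R)-5-[1,2-bis(tert-butyldimethylsilyloxy)-3-iodobut-3-en-1-yl]-4-methylfuran-2(5H)-one, C14–C16 as in the target | C=C(I)[C@H](O[Si](C)(C)C(C)(C)C)[C@@H](O[Si](C)(C)C(C)(C)C)[C@@H]1OC(=O)C=C1C | intermediate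
37 | alkylzinc iodide from 26 (C12–ZnI; not isolated) | I[Zn]CC[C@@H]1[C@@]2(C)CCC[C@@](C)(COCc3ccc4ccccc4c3)[C@@H]2[C@@H](O[Si](CC)(CC)CC)C[C@@]1(C)O[Si](CC)(CC)CC | intermediate
38 | coupled product: target skeleton with C18 as CH2O-naphthylmethyl, 6- and 8-O-triethylsilyl, 14- and 15-O-tert-butyldimethylsilyl | C=C(CC[C@@H]1[C@@]2(C)CCC[C@@](C)(COCc3ccc4ccccc4c3)[C@@H]2[C@@H](O[Si](CC)(CC)CC)C[C@@]1(C)O[Si](CC)(CC)CC)[C@H](O[Si](C)(C)C(C)(C)C)[C@@H](O[Si](C)(C)C(C)(C)C)[C@@H]1OC(=O)C=C1C | intermediate
39 | C18 primary alcohol (38 without the naphthylmethyl group) | C=C(CC[C@@H]1[C@@]2(C)CCC[C@@](C)(CO)[C@@H]2[C@@H](O[Si](CC)(CC)CC)C[C@@]1(C)O[Si](CC)(CC)CC)[C@H](O[Si](C)(C)C(C)(C)C)[C@@H](O[Si](C)(C)C(C)(C)C)[C@@H]1OC(=O)C=C1C | intermediate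
40 | C18 aldehyde, tetrasilyl ether of the target | C=C(CC[C@@H]1[C@@]2(C)CCC[C@@](C)(C=O)[C@@H]2[C@@H](O[Si](CC)(CC)CC)C[C@@]1(C)O[Si](CC)(CC)CC)[C@H](O[Si](C)(C)C(C)(C)C)[C@@H](O[Si](C)(C)C(C)(C)C)[C@@H]1OC(=O)C=C1C | intermediate
41 | CNP0156243.1 | C=C(CC[C@@H]1[C@@]2(C)CCC[C@@](C)(C=O)[C@@H]2[C@@H](O)C[C@@]1(C)O)[C@H](O)[C@@H](O)[C@@H]1OC(=O)C=C1C | target

Total step count: 31. Longest linear sequence: 25 steps (steps 1–21 and 28–31); the side-arm branch has 6 steps (22–27) before the union.

Steps most likely to fail

Step 17 (key step, new method). The C8 cation may lose a proton or take up chloride before the carboxylate reaches it, or the trans lactone may equilibrate to the cis isomer.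

Step 6. Acyl transfer may end on the enolate oxygen without return, or the liberated imidazolide may cleave the non-enolisable 1,3-dicarbonyl product. The fallback replaces tether control by catalyst control and sets out from 7. Silylation (TBSCl, imidazole) gives the silyl ether ketone F1, and LiHMDS/allyl chloroformate gives its allyl enol carbonate F2. A second decarboxylative allylation with Pd2(dba)3 and the enantiomeric ligand (R)-t-BuPHOX gives the cis-dimethyl (2R,6S) allyl ketone F3. Isomerisation with RuHCl(CO)(PPh3)3 gives the propenyl ketone F4, and ozonolysis (O3; Me2S) gives the keto aldehyde F5. Desilylation with HF·pyridine lets the C18 hydroxyl close onto the aldehyde to give the bridged lactol F6, which is oxidised (Ag2CO3 on Celite) to keto lactone 9, where the route is rejoined.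

Step 14. Face selection at C9 may be poor because both alkene faces lie next to the quaternary C10, and bond formation at this neopentyl terminus may be slow enough for the ketene acetal to decompose. The fallback sets C9 by an auxiliary-controlled conjugate addition and sets out from lactol 13. Wittig reaction with (R)-4-benzyl-3-[(triphenylphosphoranylidene)acetyl]oxazolidin-2-one gives the (E)-enoyl imide F7, and 2-(bromomethyl)naphthalene with Ag2O gives its 18-O-naphthylmethyl ether F8. Isopropenylmagnesium bromide with CuBr·SMe2 adds to the chelated s-cis imide on the face left open by the benzyl group and gives the isopropenyl adduct F9 with the C9 configuration of the target. LiOH/H2O2 removes the auxiliary to give the silyl ether acid F10, and TBAF then gives hydroxy acid 20, where the route is rejoined.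

Further compounds
F1 | step 6 | (2S)-2-[(tert-butyldimethylsilyloxy)methyl]-2,6-dimethylcyclohexanone | CC1CCC[C@@](C)(CO[Si](C)(C)C(C)(C)C)C1=O
F2 | step 6 | allyl enol carbonate of F1 | C=CCOC(=O)OC1=C(C)CCC[C@@]1(C)CO[Si](C)(C)C(C)(C)C
F3 | step 6 | (2R,6S)-2-allyl-6-[(tert-butyldimethylsilyloxy)methyl]-2,6-dimethylcyclohexanone (methyls cis) | C=CC[C@@]1(C)CCC[C@@](C)(CO[Si](C)(C)C(C)(C)C)C1=O
F4 | step 6 | (E)-prop-1-enyl isomer of F3 | C/C=C/[C@@]1(C)CCC[C@@](C)(CO[Si](C)(C)C(C)(C)C)C1=O
F5 | step 6 | 3-[(tert-butyldimethylsilyloxy)methyl]-1,3-dimethyl-2-oxocyclohexane-1-carbaldehyde (methyls cis) | O=C[C@@]1(C)CCC[C@@](C)(CO[Si](C)(C)C(C)(C)C)C1=O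
F6 | step 6 | 2-hydroxy-1,5-dimethyl-3-oxabicyclo[3.3.1]nonan-9-one (bridged lactol, both anomers) | OC1[C@@]2(C)CCC[C@@](C)(CO1)C2=O
F7 | step 14 | (R)-4-benzyl-3-[(E)-3-(ring A)prop-2-enoyl]oxazolidin-2-one with free C18 hydroxyl and C6 silyl ether | O=C(/C=C/[C@@]1(C)CCC[C@@](C)(CO)[C@@H]1CO[Si](C)(C)C(C)(C)C)N1[C@H](Cc2ccccc2)COC1=O
F8 | step 14 | 18-O-(2-naphthylmethyl) ether of F7 | O=C(/C=C/[C@@]1(C)CCC[C@@](C)(COCc2ccc3ccccc3c2)[C@@H]1CO[Si](C)(C)C(C)(C)C)N1[C@H](Cc2ccccc2)COC1=O
F9 | step 14 | isopropenyl conjugate adduct of F8 (C9 as in the target) | O=C(C[C@@H](C(C)=C)[C@@]1(C)CCC[C@@](C)(COCc2ccc3ccccc3c2)[C@@H]1CO[Si](C)(C)C(C)(C)C)N1[C@H](Cc2ccccc2)COC1=O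
F10 | step 14 | silyl ether acid (20 as its C6 tert-butyldimethylsilyl ether) | OC(=O)C[C@@H](C(C)=C)[C@@]1(C)CCC[C@@](C)(COCc2ccc3ccccc3c2)[C@@H]1CO[Si](C)(C)C(C)(C)C
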